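The forms of the catalyst always sum to what was charged, so a catalyst that is being lost can be followed by one number: turnovers, the product made per catalyst charged.

| setting | birch | cedar | maple | amber | red |
|---|---|---|---|---|---|
| substrate | 0.50 mM | 0.50 mM | 0.63 mM | 1.5 mM | 0.50 mM |
| precatalyst | 7.7 µM | 13 µM | 15 µM | 10 µM | 15 µM |
| remark | run made earlier | run made earlier | run made earlier |  |  |
| time |  |  |  | 2.0 min | 2.0 min |

| run | time / s | product / % | substrate / % |
|---|---|---|---|
| birch | 10.0 | 1 | 100 |
| birch | 15.0 | 4 | 96 |
| birch | 30.0 | 9 | 92 |
| birch | 50.0 | 12 | 86 |
| birch | 60.0 | 15 | 83 |
| birch | 80.0 | 21 | 79 |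
| cedar | 15.0 | 3 | 93 |
| cedar | 30.0 | 11 | 84 |
| cedar | 40.0 | 18 | 81 |
| cedar | 60.0 | 22 | 75 |
| cedar | 80.0 | 28 | 68 |
| maple | 10.0 | 2 | 97 |
| maple | 12.0 | 4 | 95 |
| maple | 25.0 | 10 | 88 |
| maple | 40.0 | 18 | 82 |
| maple | 80.0 | 28 | 69 |

(standard deviation of a reading: 2 percentage points)

- the winner by amount of product, in percent of the substrate charged; "neither" if no more than 2 percentage points parts them (amber / red / neither)
- how much product is there at the end, in percent of the substrate charged: amber
- how much product is there at the end, in percent of the substrate charged: red

- in percentages every species weighs as the substrate in it: one spent catalyst A counts as two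
- the numbers in the tables scatter by 2 percentage points (one standard deviation)
- on the list of suspects stand: catalyst intermediate B -> spent catalyst B; catalyst intermediate A + product -> spent catalyst A; catalyst intermediate A <-> catalyst intermediate B; precatalyst -> free catalyst; substrate + free catalyst <-> catalyst intermediate A; catalyst intermediate B -> free catalyst + product

**What do you count?** Cedar reads 18% product at 40.0 s and 28% at 80.0 s. That is 6.92 turnovers in the first stretch and 3.85 in the second, of equal length. Maple reads the same two percentages at those times.

**So the count slows. Where does it stop?** I assume each stretch yields the same fraction of the one before. The series then sums to the turnover budget (the total turnover number), the count per catalyst charged when the catalyst is spent: 15.6.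

**Red?** A third stretch ends at 2.0 min and brings the count to 12.9. With c(product) = count × c(precatalyst), red reaches 38.7% of its charge.

**Amber?** Amber holds more substrate, so its round may run ahead of cedar's. I place it between the same count, 8.60%, and the full budget, 10.4%, and commit to the upper end. The budget makes 0.156 mM, well below the 1.5 mM charged, so the catalyst gives out before the substrate does in amber.

**Does the count carry across charges?** Not exactly. Birch counts 13.6 at 80.0 s against cedar's 10.8, and the scatter of one birch reading is worth 1.30 turnovers. Red still wins by far more than the margin of 2 percentage points.

The forecast says red, with 37% for red and 14% for amber, above my amber figure: “Red resembles cedar with slightly more catalyst”.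

The flask gives red: red 39.0%, amber 11.5%.

    catalyst intermediate B → spent catalyst B (k = 0.0329 /s)
    catalyst intermediate A + product → spent catalyst A (k = 247 /M/s)
    catalyst intermediate A ⇌ catalyst intermediate B (K = 0.820, k = 83.7 /s)
    precatalyst → free catalyst (k = 0.272 /s)
    substrate + free catalyst ⇌ catalyst intermediate A (K = 34000 /M, k = 881 /M/s)
    catalyst intermediate B → free catalyst + product (k = 1.15 /s)

In red at 2.00 min, catalyst intermediate B makes free catalyst + product 35 times as fast as it goes to spent catalyst B; that ratio times the share ending as spent catalyst B gives the product made per catalyst charged, and the count is this less the share ending as spent catalyst A, each of which took up one product. Red at 20.0 min holds 47.9% product, a count of 16.0 against the budget of 15.6, with 47.2% as spent catalyst B and 52.8% as spent catalyst A, and the rule gives 16.0. Amber at 20.0 min holds 12.2%, a count of 18.4, with 53.8% as spent catalyst B and 46.2% as spent catalyst A, and the rule gives 18.4.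

The numbers in the tables were generated by integration with constants of no real substance, noise included.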